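The dihydropyranone is cut at C2–C3 and O1–C6, so that C2 with both its oxygens is one molecule of CO2. In the key step a copper catalyst carboxylates a (Z)-alkenylboronate at C3; the carboxylate, held over C6 by the cis C3=C4 bond, displaces a C6 mesylate with inversion and closes the ring by 6-exo-tet O-alkylation. The precursor is an open chain whose C6 mesylate and C4' silyl ether (side chain C1'–C15' counted from C6) stem from two (S)-epichlorohydrin units joined by dithiane linchpins at C2' and C6'. The 1,3-anti C6/C2' relation thus arises from an all-syn chain; both masked ketones are finally reduced syn from the C4' hydroxyl.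

Key step: step 7

Remark: ring atoms are O1, C2(=O), C3=C4, C5, C6 and the side-chain carbinols are C2', C4', C6'; compounds 1, 2, 4 and 8 are taken as commercial.

Step 1
Reactants: 1 decanal; 2 propane-1,3-dithiol
Product: 3 2-nonyl-1,3-dithiane
Conditions: BF3·OEt2 (cat.), CH2Cl2, 0 °C to rt
Reagents that add atoms: none
Why: Lewis-acid-catalysed dithioacetalization turns the aldehyde carbon into the C6' acyl-anion equivalent needed for Corey–Seebach umpolung and creates no stereocenter.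

Step 2
Reactants: 3 2-nonyl-1,3-dithiane; 4 (2S)-2-(chloromethyl)oxirane [(S)-epichlorohydrin]
Product: 7 2-nonyl-2-{[(2S)-oxiran-2-yl]methyl}-1,3-dithiane, via lithiated dithiane 5 (not isolated), via lithium chlorohydrin alkoxide 6 (not isolated)
Conditions: n-BuLi, THF, −30 °C; then 4, −78 °C to rt
Reagents that add atoms: none
Why: Corey–Seebach alkylation in which the 2-lithiodithiane opens the epoxide of 4 at its CH2 terminus and the chlorohydrin alkoxide then closes onto the CH2Cl carbon, so that the C–O stereocenter of 4 is never broken and becomes C4' of the target.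

Step 3
Reactants: 8 2-(tert-butyldimethylsilyl)-1,3-dithiane; 7 2-nonyl-2-{[(2S)-oxiran-2-yl]methyl}-1,3-dithiane; 4 (2S)-2-(chloromethyl)oxirane
Product: 13 tert-butyldimethyl{[(2S)-1-(2-nonyl-1,3-dithian-2-yl)-3-(2-{[(2S)-oxiran-2-yl]methyl}-1,3-dithian-2-yl)propan-2-yl]oxy}silane, via lithiated silyl dithiane 9 (not isolated), via lithium alkoxide adduct 10 (not isolated), via Brook-rearranged carbanion 11 (not isolated), via second chlorohydrin alkoxide 12 (not isolated)
Conditions: 8, t-BuLi, Et2O, −78 to −45 °C; 7, −78 to −25 °C; then 4, HMPA, THF, −78 °C to rt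
Reagents that add atoms: none
Why: Silyl-dithiane anion relay coupling in which lithiated 8 opens 7 at its epoxide CH2 in ether, HMPA then triggers a 1,4-Brook rearrangement that silylates the C4' oxygen and moves the carbanion to C2', and this anion opens a second molecule of 4 at CH2 before chloride displacement forms the terminal epoxide whose stereocenter (the future C6) is carried over unchanged from 4.

Step 4
Reactants: 13 tert-butyldimethyl{[(2S)-1-(2-nonyl-1,3-dithian-2-yl)-3-(2-{[(2S)-oxiran-2-yl]methyl}-1,3-dithian-2-yl)propan-2-yl]oxy}silane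
Product: 14 (2R)-1-{2-[(2S)-2-[(tert-butyldimethylsilyl)oxy]-3-(2-nonyl-1,3-dithian-2-yl)propyl]-1,3-dithian-2-yl}pent-4-yn-2-ol
Conditions: LiC≡CH·H2NCH2CH2NH2, DMSO, rt
Reagents that add atoms: lithium acetylide–ethylenediamine complex, [Li]C#C.NCCN
Why: SN2 opening of the terminal epoxide by acetylide at the unhindered CH2 carbon (C5) installs C4 and C3 as a terminal alkyne and leaves the C6–O bond with its configuration untouched.

Step 5
Reactants: 14 (2R)-1-{2-[(2S)-2-[(tert-butyldimethylsilyl)oxy]-3-(2-nonyl-1,3-dithian-2-yl)propyl]-1,3-dithian-2-yl}pent-4-yn-2-ol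
Product: 15 (2R)-1-{2-[(2S)-2-[(tert-butyldimethylsilyl)oxy]-3-(2-nonyl-1,3-dithian-2-yl)propyl]-1,3-dithian-2-yl}pent-4-yn-2-yl methanesulfonate
Conditions: MsCl, Et3N, CH2Cl2, 0 °C
Reagents that add atoms: methanesulfonyl chloride, CS(=O)(=O)Cl
Why: O-Sulfonylation of the only free hydroxyl proceeds with retention at C6 and makes C6 the electrophile for the later ring closure.

Step 6
Reactants: 15 (2R)-1-{2-[(2S)-2-[(tert-butyldimethylsilyl)oxy]-3-(2-nonyl-1,3-dithian-2-yl)propyl]-1,3-dithian-2-yl}pent-4-yn-2-yl methanesulfonate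
Product: 17 (2R,4Z)-5-(5,5-dimethyl-1,3,2-dioxaborinan-2-yl)-1-{2-[(2S)-2-[(tert-butyldimethylsilyl)oxy]-3-(2-nonyl-1,3-dithian-2-yl)propyl]-1,3-dithian-2-yl}pent-4-en-2-yl methanesulfonate, via catechol alkenylboronate 16 (not isolated)
Conditions: catecholborane, [Rh(cod)Cl]2 (cat.), P(i-Pr)3, Et3N, cyclohexane, rt; then 2,2-dimethylpropane-1,3-diol, rt
Reagents that add atoms: catecholborane (1,3,2-benzodioxaborole), B1Oc2ccccc2O1; 2,2-dimethylpropane-1,3-diol, CC(C)(CO)CO
Why: Rhodium-catalysed trans-hydroboration of the terminal alkyne through a rhodium vinylidene places boron on the terminal carbon C3 cis to the C4–C5 bond and so gives the (Z)-alkenylboronate, which is exchanged in the same flask for the sturdier neopentyl glycol ester, while homogeneous monovalent rhodium–phosphine catalysts are expected to tolerate the hindered thioacetals and no stereocenter is touched.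

Step 7
Reactants: 17 (2R,4Z)-5-(5,5-dimethyl-1,3,2-dioxaborinan-2-yl)-1-{2-[(2S)-2-[(tert-butyldimethylsilyl)oxy]-3-(2-nonyl-1,3-dithian-2-yl)propyl]-1,3-dithian-2-yl}pent-4-en-2-yl methanesulfonate
Product: 19 (6S)-6-({2-[(2S)-2-[(tert-butyldimethylsilyl)oxy]-3-(2-nonyl-1,3-dithian-2-yl)propyl]-1,3-dithian-2-yl}methyl)-5,6-dihydro-2H-pyran-2-one, via potassium (Z)-enoate 18 (not isolated)
Conditions: chloro[1,3-bis(2,6-diisopropylphenyl)imidazol-2-ylidene]copper (cat.), KOt-Bu, CO2 (1 atm), THF, 70 °C; then DMF, 60 °C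
Reagents that add atoms: carbon dioxide, O=C=O
Why: The tert-butoxide-activated boronate transmetalates to the monovalent copper–carbene complex with retention of the Z geometry, CO2 inserts into the Cu–C3 bond to forge C2–C3, and salt metathesis releases the potassium (Z)-enoate 18 while regenerating the copper alkoxide. The closest known reaction types are the copper-catalysed carboxylation of alkenylboronic esters with CO2 and the invertive lactonization of carboxylate salts onto secondary sulfonates in dipolar aprotic solvents. The only ring formed, the six-membered lactone, closes by 6-exo-tet attack of a carboxylate oxygen on C6, which forms O1–C6. The C6 stereocenter is set by SN2 inversion of the (R)-mesylate derived from (S)-epichlorohydrin, which gives the (S) configuration that is 1,3-anti to the later C2' hydroxyl. The step needs O-alkylation to outrun E2 elimination toward C5 and needs the alkene to stay cis: the cis C3=C4 bond holds the carboxylate within reach of C6 in an unstrained six-membered transition state, the base is bound as the borate before heating, and the C2' and C6' carbonyls are masked as dithianes so that no enolate-driven β-elimination is possible.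

Step 8
Reactants: 19 (6S)-6-({2-[(2S)-2-[(tert-butyldimethylsilyl)oxy]-3-(2-nonyl-1,3-dithian-2-yl)propyl]-1,3-dithian-2-yl}methyl)-5,6-dihydro-2H-pyran-2-one
Product: 21 (6S)-6-[(4S)-4-hydroxy-2,6-dioxopentadecyl]-5,6-dihydro-2H-pyran-2-one, via diketone silyl ether 20 (not isolated)
Conditions: PhI(O2CCF3)2, MeCN/H2O, 0 °C; then 48% aq. HF, rt
Reagents that add atoms: water, O
Why: Oxidative dethioacetalization with the trivalent iodine reagent in wet acetonitrile unveils both ketones without harming the enoate and aqueous HF then removes the silyl group from the C4' oxygen, the acidic medium avoiding β-elimination of the C6 acyloxy group so that no stereocenter is affected.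

Step 9
Reactants: 21 (6S)-6-[(4S)-4-hydroxy-2,6-dioxopentadecyl]-5,6-dihydro-2H-pyran-2-one
Product: 22 (6S)-6-[(2S,4S,6S)-2,4,6-trihydroxypentadecyl]-5,6-dihydro-2H-pyran-2-one
Conditions: catecholborane (excess), THF, −10 °C; then aq. sodium potassium tartrate
Reagents that add atoms: none
Why: Hydroxyl-directed 1,3-syn reduction (catecholborane variant of the Narasaka–Prasad reduction) in which the C4' alkoxyborane chelates each β-carbonyl in turn in a six-membered half-chair and hydride from a second borane adds to the exposed face, which sets C2' and C6' syn to C4' (both S), while the transoid enoate of the lactone is inert to uncatalysed catecholborane.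

Compound list
1 | decanal | CCCCCCCCCC=O | starting material
2 | propane-1,3-dithiol | SCCCS | starting material
3 | 2-nonyl-1,3-dithiane | CCCCCCCCCC1SCCCS1 | intermediate
4 | (2S)-2-(chloromethyl)oxirane, (S)-epichlorohydrin | ClC[C@@H]1CO1 | starting material
5 | 2-lithio-2-nonyl-1,3-dithiane | CCCCCCCCCC1([Li])SCCCS1 | intermediate
6 | lithium (2S)-1-chloro-3-(2-nonyl-1,3-dithian-2-yl)propan-2-olate | CCCCCCCCCC1(SCCCS1)C[C@H](O[Li])CCl | intermediate
7 | 2-nonyl-2-{[(2S)-oxiran-2-yl]methyl}-1,3-dithiane | CCCCCCCCCC1(SCCCS1)C[C@H]2CO2 | intermediate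
8 | 2-(tert-butyldimethylsilyl)-1,3-dithiane | CC(C)(C)[Si](C)(C)C1SCCCS1 | starting material
9 | 2-(tert-butyldimethylsilyl)-2-lithio-1,3-dithiane | CC(C)(C)[Si](C)(C)C1([Li])SCCCS1 | intermediate
10 | lithium (2S)-1-[2-(tert-butyldimethylsilyl)-1,3-dithian-2-yl]-3-(2-nonyl-1,3-dithian-2-yl)propan-2-olate | CCCCCCCCCC1(SCCCS1)C[C@H](O[Li])CC2(SCCCS2)[Si](C)(C)C(C)(C)C | intermediate
11 | 2-lithio-2-[(2R)-2-[(tert-butyldimethylsilyl)oxy]-3-(2-nonyl-1,3-dithian-2-yl)propyl]-1,3-dithiane (same spatial arrangement as in 10; the descriptor changes because lithium ranks below carbon) | CCCCCCCCCC1(SCCCS1)C[C@H](O[Si](C)(C)C(C)(C)C)CC2([Li])SCCCS2 | intermediate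
12 | lithium (2S)-1-{2-[(2S)-2-[(tert-butyldimethylsilyl)oxy]-3-(2-nonyl-1,3-dithian-2-yl)propyl]-1,3-dithian-2-yl}-3-chloropropan-2-olate | CCCCCCCCCC1(SCCCS1)C[C@H](O[Si](C)(C)C(C)(C)C)CC2(SCCCS2)C[C@H](O[Li])CCl | intermediate
13 | tert-butyldimethyl{[(2S)-1-(2-nonyl-1,3-dithian-2-yl)-3-(2-{[(2S)-oxiran-2-yl]methyl}-1,3-dithian-2-yl)propan-2-yl]oxy}silane | CCCCCCCCCC1(SCCCS1)C[C@H](O[Si](C)(C)C(C)(C)C)CC2(SCCCS2)C[C@H]3CO3 | intermediate
14 | (2R)-1-{2-[(2S)-2-[(tert-butyldimethylsilyl)oxy]-3-(2-nonyl-1,3-dithian-2-yl)propyl]-1,3-dithian-2-yl}pent-4-yn-2-ol | CCCCCCCCCC1(SCCCS1)C[C@H](O[Si](C)(C)C(C)(C)C)CC2(SCCCS2)C[C@H](O)CC#C | intermediate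
15 | (2R)-1-{2-[(2S)-2-[(tert-butyldimethylsilyl)oxy]-3-(2-nonyl-1,3-dithian-2-yl)propyl]-1,3-dithian-2-yl}pent-4-yn-2-yl methanesulfonate | CCCCCCCCCC1(SCCCS1)C[C@H](O[Si](C)(C)C(C)(C)C)CC2(SCCCS2)C[C@H](OS(C)(=O)=O)CC#C | intermediate
16 | (2R,4Z)-5-(1,3,2-benzodioxaborol-2-yl)-1-{2-[(2S)-2-[(tert-butyldimethylsilyl)oxy]-3-(2-nonyl-1,3-dithian-2-yl)propyl]-1,3-dithian-2-yl}pent-4-en-2-yl methanesulfonate | CCCCCCCCCC1(SCCCS1)C[C@H](O[Si](C)(C)C(C)(C)C)CC2(SCCCS2)C[C@H](OS(C)(=O)=O)C/C=C\B3Oc4ccccc4O3 | intermediate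
17 | (2R,4Z)-5-(5,5-dimethyl-1,3,2-dioxaborinan-2-yl)-1-{2-[(2S)-2-[(tert-butyldimethylsilyl)oxy]-3-(2-nonyl-1,3-dithian-2-yl)propyl]-1,3-dithian-2-yl}pent-4-en-2-yl methanesulfonate | CCCCCCCCCC1(SCCCS1)C[C@H](O[Si](C)(C)C(C)(C)C)CC2(SCCCS2)C[C@H](OS(C)(=O)=O)C/C=C\B3OCC(C)(C)CO3 | intermediate
18 | potassium (2Z,5R)-6-{2-[(2S)-2-[(tert-butyldimethylsilyl)oxy]-3-(2-nonyl-1,3-dithian-2-yl)propyl]-1,3-dithian-2-yl}-5-[(methanesulfonyl)oxy]hex-2-enoate | CCCCCCCCCC1(SCCCS1)C[C@H](O[Si](C)(C)C(C)(C)C)CC2(SCCCS2)C[C@H](OS(C)(=O)=O)C/C=C\C(=O)[O-].[K+] | intermediate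
19 | (6S)-6-({2-[(2S)-2-[(tert-butyldimethylsilyl)oxy]-3-(2-nonyl-1,3-dithian-2-yl)propyl]-1,3-dithian-2-yl}methyl)-5,6-dihydro-2H-pyran-2-one | CCCCCCCCCC1(SCCCS1)C[C@H](O[Si](C)(C)C(C)(C)C)CC2(SCCCS2)C[C@@H]3CC=CC(=O)O3 | intermediate
20 | (6S)-6-[(4S)-4-[(tert-butyldimethylsilyl)oxy]-2,6-dioxopentadecyl]-5,6-dihydro-2H-pyran-2-one | CCCCCCCCCC(=O)C[C@H](O[Si](C)(C)C(C)(C)C)CC(=O)C[C@@H]1CC=CC(=O)O1 | intermediate
21 | (6S)-6-[(4S)-4-hydroxy-2,6-dioxopentadecyl]-5,6-dihydro-2H-pyran-2-one | CCCCCCCCCC(=O)C[C@H](O)CC(=O)C[C@@H]1CC=CC(=O)O1 | intermediate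
22 | (6S)-6-[(2S,4S,6S)-2,4,6-trihydroxypentadecyl]-5,6-dihydro-2H-pyran-2-one | CCCCCCCCC[C@H](O)C[C@H](O)C[C@H](O)C[C@@H]1CC=CC(=O)O1 | target

Total steps: 9. Longest linear sequence: 9 steps (1 to 22).

Steps most likely to fail

Step 7. E2 loss of methanesulfonate toward C5, which would give a conjugated diene, or protodeboronation may outpace carboxylation and the 6-exo-tet O-alkylation. The fallback sets out from 13 and comes back at 19. The epoxide of 13 is opened at its CH2 carbon with vinylmagnesium bromide and catalytic CuI to give the homoallylic alcohol (2R)-1-{2-[(2S)-2-[(tert-butyldimethylsilyl)oxy]-3-(2-nonyl-1,3-dithian-2-yl)propyl]-1,3-dithian-2-yl}pent-4-en-2-ol F1. Mitsunobu esterification with acrylic acid (PPh3, DIAD) inverts C6 and should give the acrylate (2S)-1-{2-[(2S)-2-[(tert-butyldimethylsilyl)oxy]-3-(2-nonyl-1,3-dithian-2-yl)propyl]-1,3-dithian-2-yl}pent-4-en-2-yl prop-2-enoate F2. Ring-closing metathesis with the second-generation Grubbs catalyst then forms C3=C4 and delivers 19.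

Step 6. The four thioacetal sulfur atoms may bind the rhodium catalyst and stall the vinylidene pathway, or slow turnover may let the (Z)-alkenylboronate isomerize to the E isomer, which cannot lactonize. The fallback sets out from 15 and comes back at 21. Both dithianes of 15 are exchanged for dioxolanes with PhI(O2CCF3)2 and ethylene glycol in MeCN to give the sulfur-free mesylate (2R)-1-{2-[(2S)-2-[(tert-butyldimethylsilyl)oxy]-3-(2-nonyl-1,3-dioxolan-2-yl)propyl]-1,3-dioxolan-2-yl}pent-4-yn-2-yl methanesulfonate F3. The same trans-hydroboration and diol exchange should then give (2R,4Z)-5-(5,5-dimethyl-1,3,2-dioxaborinan-2-yl)-1-{2-[(2S)-2-[(tert-butyldimethylsilyl)oxy]-3-(2-nonyl-1,3-dioxolan-2-yl)propyl]-1,3-dioxolan-2-yl}pent-4-en-2-yl methanesulfonate F4. Carboxylative lactonization as in step 7 gives (6S)-6-({2-[(2S)-2-[(tert-butyldimethylsilyl)oxy]-3-(2-nonyl-1,3-dioxolan-2-yl)propyl]-1,3-dioxolan-2-yl}methyl)-5,6-dihydro-2H-pyran-2-one F5, and aqueous HF in MeCN hydrolyses both ketals and the silyl ether in one operation to give 21.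

Step 9. After the first carbonyl is reduced the C4' oxygen may stay tied up in a cyclic boron ester with the new carbinol, so that the second carbonyl is reduced without chelation and facial selectivity at that center is poor. The fallback sets out from 21 and comes back at 22. The twofold reduction is divided into two separate Narasaka–Prasad reductions (Et2BOMe, NaBH4, THF/MeOH, −78 °C) with release of the C4' hydroxyl in between. The first pass, run with one equivalent of each reagent and followed by cleavage of the boron ester with methanol, should give the two regioisomeric syn-diol ketones (6S)-6-[(2S,4R)-2,4-dihydroxy-6-oxopentadecyl]-5,6-dihydro-2H-pyran-2-one F6 and (6S)-6-[(4S,6S)-4,6-dihydroxy-2-oxopentadecyl]-5,6-dihydro-2H-pyran-2-one F7. The mixture is resubmitted, the free C4' hydroxyl chelates the remaining carbonyl in each isomer, and both converge on 22.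

Further compounds
F1 | step 7 | (2R)-1-{2-[(2S)-2-[(tert-butyldimethylsilyl)oxy]-3-(2-nonyl-1,3-dithian-2-yl)propyl]-1,3-dithian-2-yl}pent-4-en-2-ol | CCCCCCCCCC1(SCCCS1)C[C@H](O[Si](C)(C)C(C)(C)C)CC2(SCCCS2)C[C@H](O)CC=C
F2 | step 7 | (2S)-1-{2-[(2S)-2-[(tert-butyldimethylsilyl)oxy]-3-(2-nonyl-1,3-dithian-2-yl)propyl]-1,3-dithian-2-yl}pent-4-en-2-yl prop-2-enoate | CCCCCCCCCC1(SCCCS1)C[C@H](O[Si](C)(C)C(C)(C)C)CC2(SCCCS2)C[C@@H](OC(=O)C=C)CC=C
F3 | step 6 | (2R)-1-{2-[(2S)-2-[(tert-butyldimethylsilyl)oxy]-3-(2-nonyl-1,3-dioxolan-2-yl)propyl]-1,3-dioxolan-2-yl}pent-4-yn-2-yl methanesulfonate | CCCCCCCCCC1(OCCO1)C[C@H](O[Si](C)(C)C(C)(C)C)CC2(OCCO2)C[C@H](OS(C)(=O)=O)CC#C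
F4 | step 6 | (2R,4Z)-5-(5,5-dimethyl-1,3,2-dioxaborinan-2-yl)-1-{2-[(2S)-2-[(tert-butyldimethylsilyl)oxy]-3-(2-nonyl-1,3-dioxolan-2-yl)propyl]-1,3-dioxolan-2-yl}pent-4-en-2-yl methanesulfonate | CCCCCCCCCC1(OCCO1)C[C@H](O[Si](C)(C)C(C)(C)C)CC2(OCCO2)C[C@H](OS(C)(=O)=O)C/C=C\B3OCC(C)(C)CO3
F5 | step 6 | (6S)-6-({2-[(2S)-2-[(tert-butyldimethylsilyl)oxy]-3-(2-nonyl-1,3-dioxolan-2-yl)propyl]-1,3-dioxolan-2-yl}methyl)-5,6-dihydro-2H-pyran-2-one | CCCCCCCCCC1(OCCO1)C[C@H](O[Si](C)(C)C(C)(C)C)CC2(OCCO2)C[C@@H]3CC=CC(=O)O3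
F6 | step 9 | (6S)-6-[(2S,4R)-2,4-dihydroxy-6-oxopentadecyl]-5,6-dihydro-2H-pyran-2-one | CCCCCCCCCC(=O)C[C@H](O)C[C@H](O)C[C@@H]1CC=CC(=O)O1
F7 | step 9 | (6S)-6-[(4S,6S)-4,6-dihydroxy-2-oxopentadecyl]-5,6-dihydro-2H-pyran-2-one | CCCCCCCCC[C@H](O)C[C@H](O)CC(=O)C[C@@H]1CC=CC(=O)O1
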